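By the time of reading, 20 h, delta's substrate stands at 0%, and its target has fallen from 69.7% at 4.00 h to 15.6%. Gamma, charged with equal substrate and reagent, still holds 89.2%. What is read at that hour is therefore what has survived.

| flask | substrate | reagent | free catalyst | remark | time |
|---|---|---|---|---|---|
| delta | 0.011 M | 0.050 M (fed, over 6.0 min) | 0.55 mM | run made earlier |  |
| zeta | 0.027 M | 0.050 M (fed, over 6.0 min) | 0.55 mM | run made earlier |  |
| beta | 0.057 M | 0.050 M (fed, over 6.0 min) | 0.55 mM | run made earlier |  |
| gamma | 0.050 M | 0.050 M (fed, over 6.0 min) | 0.83 mM | run made earlier |  |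
| blue | 0.025 M | 0.0500 M (fed, over 10 min) | 0.55 mM |  | 20 h |
| grey | 0.050 M | 0.100 M (fed, over 12 min) | 0.55 mM |  | 20 h |
| ochre | 0.050 M | 0.0500 M (fed, over 6.0 min) | 0.55 mM |  | 20 h |
| amber | 0.050 M | 0.0120 M (fed, over 6.0 min) | 1.5 mM |  | 20 h |
| violet | 0.015 M | 0.0500 M (fed, over 6.0 min) | 0.55 mM |  | 20 h |

| run | time / h | target / % | substrate / % |
|---|---|---|---|
| delta | 4.00 | 69.7 | 3.5 |
| delta | 8.00 | 48.2 | 0 |
| delta | 12.0 | 32.8 | 0.1 |
| delta | 15.0 | 22.6 | 0.1 |
| delta | 20.0 | 15.6 | 0 |
| zeta | 1.50 | 65.9 | 17.7 |
| zeta | 3.00 | 78.7 | 3.7 |
| zeta | 6.00 | 75.6 | 0 |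
| zeta | 10.0 | 64.6 | 0 |
| zeta | 20.0 | 50.6 | 1.0 |
| beta | 1.50 | 51.2 | 31.7 |
| beta | 3.00 | 69.5 | 16.8 |
| beta | 6.00 | 78.9 | 8.8 |
| beta | 10.0 | 83.5 | 10.3 |
| beta | 20.0 | 82.6 | 10.1 |
| gamma | 4.00 | 87.0 | 3.2 |
| gamma | 8.00 | 90.1 | 2.8 |
| gamma | 12.0 | 90.7 | 1.8 |
| gamma | 15.0 | 89.2 | 1.8 |
| gamma | 20.0 | 89.2 | 2.6 |

(standard deviation of a reading: 1 percentage point)

- the numbers in the tables scatter with a standard deviation of 1 percentage point
- a reading or a percentage of target counts all its forms, free or not

1. the flasks by amount of target, in percent of the substrate charged, highest first, at 20 h (blue / grey / ochre / amber / violet)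
2. the same order at 2.0 h (blue / grey / ochre / amber / violet)
3. the amount of target, in percent of the substrate charged of the flask you put first, at 20 h
4. the amount of target, in percent of the substrate charged of the flask you put last, at 20 h

Delta's target is lost at a reading of 0.0936 /h. The reckoning here treats this loss as pseudo-first-order, proportional to free catalyst and to spare reagent, the share of the reagent charge beyond the substrate charge: 78.0% in delta, 70.0% in violet. Delta's rate times the time, scaled by those two ratios, gives one number, for violet 1.68: the hit number, the turnovers of over-reaction to which an average target molecule is exposed. The target fraction surviving is e to the minus that number, so violet should keep 18.6%.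

Zeta tests whether one number is enough. From 6.00 h to 20.0 h the hit number comes to 0.772, but the readings give 0.402, so it counts twice too many. Zeta's spare share is 46.0%, and blue, on the same reagent charge, has 50.0%, so the number is trusted for violet and not for blue. Grey has a doubled reagent charge, so shares do not compare: its spare reagent is 0.0500 M, more than delta's 0.0390 M, which scales its hit number to 2.40. Its substrate charge, though, is larger than zeta's, where the number counted too many, so that figure is not trusted either. Ochre has gamma's equal charges, and amber's reagent caps its target at 24.0% as limiting reagent. This reckoning therefore puts violet below amber's cap, and last provided that grey stays above it.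

The forecast gives ochre > blue > grey > violet > amber at 20 h and blue > violet > grey > ochre > amber at 2.0 h, with the top at 89% (84% to 92%) and the lowest at 22% (17% to 25%), on the grounds of “slow destruction of target by leftover reagent”. It parts from the reckoning here over the last place, which it gives to amber.

The flasks give ochre > blue > grey > amber > violet at 20 h and violet > blue > grey > ochre > amber at 2.0 h, with ochre at 90.4% and violet at 21.7%. Amber holds 23.9%, and violet's reading stands 3.1 percentage points above its hit-number figure, while its reagent ends at 46.6% of its own charge, down from a spare share of 70.0% at the start.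

    reagent + catalyst intermediate A ⇌ catalyst intermediate B (K = 22.3 /M, k = 0.681 /M/s)
    substrate + free catalyst → catalyst intermediate A (k = 0.935 /M/s)
    catalyst intermediate B → catalyst intermediate C (k = 0.496 /s)
    reagent + free catalyst + target → free catalyst + over-reaction product (k = 1.65 /M²/s)
    crystals ⇌ target, rate k5*(cs5 - [target]) while solid is left; crystals form when [target] > cs5 (solubility = 38.0 mM, k = 0.00997 /s)
    substrate ⇌ dormant form (K = 0.390, k = 8.83 × 10⁻⁵ /s)
    catalyst intermediate C ⇌ free catalyst + target (K = 0.0660 M, k = 0.167 /s)

In the neighbour of violet with 1.4 × 10⁻⁴ M of free catalyst, the hit number drops to 0.427, which leaves 65.2% as target. That flask gives 68.3%.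

Readings and results were generated by integration with constants of no real substance, and the scatter is random.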